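## Structural features

The target is a C–C linked biflavonoid. One half is a (2R)-5-hydroxy-7-methoxy-2-phenylchroman-4-one (flavanone; rings A, B, C, unprimed locants). The other is a (2'S,4'S)-7'-hydroxy-5',8'-dimethoxy-2'-phenylchroman (flavan; rings A', B', C', primed locants). The two are joined by the C6–C4' bond.

C4' is a diarylmethine that carries ring A (flanked by O5 and O7) and ring A' (flanked by O5' and the ring oxygen O1'), so it is a benzylic carbon with four ortho substituents. C2' and C4' are 1,3-related across the C3' methylene of ring C' and are trans. C2 lies seven bonds away across ring A, beyond any substrate control.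

Fragile elements:
- The β-aryloxy ketone of ring C can open to a chalcone under base, which would racemise C2.
- The electron-rich C6–C4' bond and the benzylic ethers C2'–O1' and C2–O1 can ionise under acid.
- Ring A' is tetra-oxygenated with a para-dimethoxy pattern and is easily oxidised to a quinone.

The real difficulty is to build the crowded C4' methine in one absolute configuration, to place C2' trans to it, and to fix the ring A pattern (C6 linkage, free 5-OH beside 7-OMe) without regioisomers.

The key step exploits two features. C4' stands 1,3 to the O1'–C2' bond, so C2'–C3'–C4' map onto an enal and C4a'/O1' onto an ortho carbon and hydroxyl of a phenol. Ring A' derives from the symmetric 2,5-dimethoxyresorcinol, whose two unsubstituted carbons are equivalent. Ring A keeps a local mirror symmetry (O5/O7, C4a/C8) until ring C is closed, which removes the regiochemical question there.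

## Logic of the disconnections

**27 ⇒ 25 (through 26).** Bonds cut: O5–CH3 and O7'–CH2Ph. Keeping O5 and O7 both as methyl ethers leaves ring A symmetric until ring C exists; the C4 carbonyl then singles out O5 by chelation. This removes any need for orthogonal protection of O5. The forward step must cleave only the chelated methyl ether and the benzyl ether, cold, without opening either heterocycle.

**25 ⇒ 23 (through 24).** Bond cut: C4–C4a (acyl–aryl). The acyl carbon attacks a ring carbon ortho to the ether oxygen; both ortho carbons are equivalent, so one constitution results and C2 is untouched. Ring C is removed and a β-aryloxy acid remains. The acylation must be mild and non-ionising.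

**23 ⇒ 22 ⇒ 20 + 21.** Bonds cut: the ester O–C2H5 (functional group interchange) and O1–C2 (aryl ether). C2 is bought as 21 and transferred with inversion, which makes the route convergent and independent of the distant chroman stereocentres. The forward steps need clean SN2 substitution at a benzylic β-hydroxy ester and saponification without loss of phenoxide.

**20 ⇒ 19.** Bond cut: O–S of the arenesulfonate. Its removal exposes the only free phenol of the molecule, so the etherification with 21 needs no site selectivity. At this stage there is no base-sensitive group.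

**19 ⇒ 18.** Bond cut: O1'–C2'. An invertive ring closure turns an open-chain carbinol, whose configuration is set by a catalyst, into the 2',4'-trans ring. The forward step must be SN2 at a secondary benzylic carbon, starting from the (R)-carbinol.

**18 ⇒ 17.** Change: C2'–H (carbinol back to ketone). An aryl alkyl ketone is an ideal substrate for catalyst-controlled transfer hydrogenation. The catalyst must override the remote C4' centre and tolerate a free phenol.

**17 ⇒ 15 (through 16).** Bond cut: C2'–C(phenyl). At the lactone oxidation level the phenyl ring enters by acyl substitution, so the ketone is reached without oxidising anything next to a free electron-rich phenol. Lactone opening also frees the O1' phenol. Mono-addition is required and is secured by the N-methoxy-N-methylamide chelate.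

**15 ⇒ 14 ⇒ 13.** Changes: oxidation level of C2' and the O7'–benzyl bond. The phenol left over from 7 must be masked before oxidation and kept distinct from the ring A oxygen. The alkylation must hit the phenol and not the lactol.

**13 ⇒ 7 + 11 (through 12), the key disconnection.** Bonds cut: C4a'–C4' and O1'–C2'. The enal 11 supplies C2'–C3'–C4' and ring A, and 7 supplies ring A' with both oxygens already in place. The whole chroman core, the hindered diarylmethine and its configuration come from two simple aromatics in one catalytic step. The forward step needs enantioface control on a hindered, donor-substituted iminium ion and mono-alkylation of 7.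

**11 ⇒ 9 ⇒ 8 (through 10).** Bonds cut: the C2'=C3' double bond (olefination) and O–S. The phenol is masked as an electron-poor sulfonate rather than a silyl ether, because a para-silyloxy group would donate into the iminium ion and is a base-labile vinylogous silyl ester. The forward steps need E geometry and no over-homologation.

**7 ⇒ 6 ⇒ 5 ⇒ 2 ⇒ 1 (through 3 and 4).** Bonds cut: two O–CH2OCH3 bonds, O–CH3, and the aryl C2–O bond. C2 of 1 is the only carbon flanked by two acetal oxygens, so directed metalation, borylation and oxidation place the fourth oxygen there. The lithiation must be regioselective.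

## Other disconnections considered

**Alternative 1:** The cut runs through ring C of the flavanone: C4a–C4, C4–C3 and O1–C2. The carbonyl carbon would come from carbon monoxide and C2/C3 from ethynylbenzene A3.
- Forward: phenol 20 would be iodinated to the iodophenol A2. Pd(PPh3)2Cl2, CO and diethylamine would then couple A2 with A3 to the ynone A4, which closes by 6-endo-dig oxa-Michael addition to the flavone A1. Asymmetric hydrogenation of C2=C3 would lead to 25.
- In favour: ring C is assembled catalytically from cheap components without phosphine oxide or hydrazide waste. The iodine fixes the regiochemistry. No β-aryloxy acid and no acidic acylation near the acid-labile C6–C4' bond are needed. On these three points it is the better plan.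
- Against: the iodide sits on a very electron-rich ring between OH and OMe, so oxidative addition and CO insertion would be slow. Direct alkynylation (leading to a benzofuran) and 5-exo closure (aurone) compete. C2 would be created by a late hydrogenation that has to override a substrate with two stereocentres, stop at the ketone, spare the benzyl ether, and give a flavanone that can racemise by ring opening.
- Comparison: it addresses only the flavanone end and leaves C4' unsolved. It is equal on regiochemical logic (both use the symmetry of ring A) and equal at best in step count from 20 (three to four steps against three). In the chosen plan C2 comes from a purchased stereocentre by SN2 inversion, which is more predictable.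

**Alternative 2:** The cut is the aryl–oxygen bond O1'–C8a'.
- Forward: the quinone carbinol A6, with C2' and C4' already in place, would add its C2' hydroxyl to C8a' (6-endo-trig oxa-Michael) and enolise to the hydroquinone A5. Double O-methylation would follow.
- In favour: C2' enters with retention, so no inversion at a benzylic carbon and no SN1 leakage; on this point it is the better plan. The closure is redox-neutral, and the nucleophile is an unhindered alcohol rather than a di-ortho-substituted phenol.
- Against: the step forms one bond and no stereocentre, so C4' would still need its own asymmetric C–C bond formation in an open chain. The quinone has to be generated oxidatively on a substrate with a second electron-rich ring. The C4' hydrogen lies next to the quinone and can tautomerise to a quinone methide, which would erase C4'. Quinone and hydroquinone can exchange redox states, and two methylations must be added afterwards.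
- Comparison: the chosen step forms C4a'–C4' and O1'–C2' and sets C4' in one operation. Alternative 2 is at least three steps longer. It is equal in that both plans set C2' by ketone reduction.

**Alternative 3:** Here O1' is inserted between C8a' and C2'.
- Forward: the enantioenriched 3-arylindan-1-one A8 would undergo Baeyer–Villiger oxidation with migration of aryl carbon C8a' to give the dihydrocoumarin A7. A7 is the silyl-protected analogue of lactone 15, so the endgame would be shared.
- In favour: it delivers the lactone oxidation level directly and saves the lactol oxidation (a point in its favour). The electron-rich aryl carbon migrates in preference to the CH2, with retention, so C4' is untouched. Catalytic routes to 3-arylindanones may give higher enantiomeric purity than an iminium reaction on a hindered enal, and there is no double-alkylation issue.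
- Against: peracids attack very electron-rich arenes (hydroxylation, quinone formation). A ketone conjugated to three oxygen donors is sluggish in this oxidation and would need acid activation, which threatens the silyl ether and the diarylmethine. A8 itself needs a separate C–C bond formation and a Friedel–Crafts ring closure in which two electron-rich rings compete. O1' is introduced by oxidation instead of being carried in from the resorcinol.
- Comparison: three to four steps to reach what the chosen plan reaches in three (annulation, benzylation, oxidation). It is equal in that C2' is set afterwards by the same reduction and closure.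

Key step: step 7

**Remarks on the chemistry.**
- The SMILES of the target corresponds to (2R) in the chromanone and (2'S,4'S) in the chroman, the latter pair trans.
- Rotation about C6–C4' is taken as hindered but not frozen, so no separable atropisomers are considered.
- The key-step partners and the lactol were checked atom by atom against the target and needed no correction. The one design change is the phenol protecting group of the enal (arenesulfonate instead of trialkylsilyl ether); skeleton, bonds formed and ring closed are unchanged.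
- The diarylmethine carbon keeps one spatial arrangement throughout. Its descriptor reads R in the open-chain compounds 12 and 16–18 and S in the ring-closed ones, only because the priority of the two aryl groups switches.

## Route

Step 1
Reactants: 1 5-methoxybenzene-1,3-diol (5-methoxyresorcinol)
Product: 2 1-methoxy-3,5-bis(methoxymethoxy)benzene
Conditions: MOMCl, i-Pr2NEt, CH2Cl2, 0 °C → rt
Reagents that add atoms: chloromethyl methyl ether, COCCl
Why: Williamson-type O-alkylation of both phenols by the reactive α-chloro ether; the methoxymethyl ethers are the coordinating groups needed for the next step.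

Step 2
Reactants: 2 1-methoxy-3,5-bis(methoxymethoxy)benzene
Product: 5 4-methoxy-2,6-bis(methoxymethoxy)phenol, via aryllithium 3 (not isolated), via boronate 4 (not isolated)
Conditions: n-BuLi, THF, 0 °C; B(OMe)3, −78 °C → rt; AcOH, 30% H2O2, 0 °C → rt
Reagents that add atoms: hydrogen peroxide, OO
Why: Directed ortho-metalation at the carbon flanked by two chelating acetal oxygens, electrophilic borylation, then oxidative 1,2-shift of the aryl group from boron to oxygen (borylation–oxidation); double coordination secures the regiochemistry.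

Step 3
Reactants: 5 4-methoxy-2,6-bis(methoxymethoxy)phenol
Product: 6 2,5-dimethoxy-1,3-bis(methoxymethoxy)benzene
Conditions: MeI, K2CO3, acetone, reflux
Reagents that add atoms: iodomethane, CI
Why: Williamson etherification of the single free phenol; it should be run promptly because 5 is air-sensitive.

Step 4
Reactants: 6 2,5-dimethoxy-1,3-bis(methoxymethoxy)benzene
Product: 7 2,5-dimethoxybenzene-1,3-diol
Conditions: 3 M HCl, MeOH, 50 °C, Ar
Reagents that add atoms: none
Why: Acid-catalysed transacetalisation removes both methoxymethyl groups, while aryl methyl ethers are inert to dilute acid.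

Step 5
Reactants: 8 4-hydroxy-2,6-dimethoxybenzaldehyde
Product: 9 4-formyl-3,5-dimethoxyphenyl 4-methylbenzenesulfonate
Conditions: TsCl, Et3N, DMAP (cat.), CH2Cl2, 0 °C → rt
Reagents that add atoms: 4-methylbenzenesulfonyl chloride, Cc1ccc(cc1)S(=O)(=O)Cl
Why: O-sulfonylation of the phenol; the sulfonate is inert to ylides, Grignard reagents at low temperature and mild acid, and unlike a silyl ether it does not donate into the later iminium ion.

Step 6
Reactants: 9 4-formyl-3,5-dimethoxyphenyl 4-methylbenzenesulfonate
Product: 11 3,5-dimethoxy-4-[(E)-3-oxoprop-1-enyl]phenyl 4-methylbenzenesulfonate, via vinyl dioxolane 10 (not isolated)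
Conditions: (1,3-dioxolan-2-ylmethyl)triphenylphosphonium bromide, KN(SiMe3)2, THF, 0 °C; 9, 0 °C → rt; then 2 M HCl, rt
Reagents that add atoms: (1,3-dioxolan-2-ylmethyl)triphenylphosphonium bromide, [Br-].C1COC(C[P+](c2ccccc2)(c2ccccc2)c2ccccc2)O1; water, O
Why: Wittig olefination with a masked formylmethylene ylide (two-carbon homologation), then acetal hydrolysis during which acid equilibrates the alkene to the conjugated E isomer; the masked reagent cannot homologate the product a second time.

Step 7
Reactants: 7 2,5-dimethoxybenzene-1,3-diol; 11 3,5-dimethoxy-4-[(E)-3-oxoprop-1-enyl]phenyl 4-methylbenzenesulfonate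
Product: 13 4-[(4S)-2,7-dihydroxy-5,8-dimethoxychroman-4-yl]-3,5-dimethoxyphenyl 4-methylbenzenesulfonate (lactol; both C2 epimers), via open-chain aldehyde 12 (not isolated)
Conditions: (S)-2-[diphenyl(trimethylsilyloxy)methyl]pyrrolidine (20 mol%), PhCO2H (20 mol%), 7 (3 equiv), CH2Cl2, 0 °C → rt, Ar
Reagents that add atoms: none
Why: The amine condenses with 11 to the (E)-s-trans iminium ion; 7, with benzoate as general base, attacks C-β through a ring carbon that is ortho to one hydroxyl and para to the other (Friedel–Crafts conjugate addition), and the resulting enamine is protonated and hydrolysed to aldehyde 12. The neighbouring phenol then adds to the aldehyde to give lactol 13, which withdraws the adduct from the reverse reaction. The closest known reaction type is the diarylprolinol silyl ether catalysed Friedel–Crafts alkylation/hemiacetalisation of naphthols and electron-rich phenols with cinnamaldehydes to 4-arylchroman-2-ols. Ring C' closes in the 6-exo-trig mode (phenol oxygen onto the aldehyde carbon, forming O1'–C2' after C4a'–C4'). The one new fixed stereocentre, C4', is controlled by the catalyst: the diphenyl(silyloxy)methyl group should shield the Re face of C-β so that the arene adds to the Si face, which corresponds to (4S); C2' forms as an inconsequential anomeric mixture. The step needs C- over O-alkylation (O-adducts revert, the C-adduct is trapped as lactol) and site selectivity (both free carbons of 7 are equivalent by symmetry, so the leftover hydroxyl is already the 7'-OH). It also needs mono-alkylation (excess 7, recoverable) and dominance of the catalysed pathway over acid-promoted background addition (the sulfonate keeps the iminium ion electrophilic enough to react at or below room temperature).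

Step 8
Reactants: 13 4-[(4S)-2,7-dihydroxy-5,8-dimethoxychroman-4-yl]-3,5-dimethoxyphenyl 4-methylbenzenesulfonate
Product: 14 4-[(4S)-7-(benzyloxy)-2-hydroxy-5,8-dimethoxychroman-4-yl]-3,5-dimethoxyphenyl 4-methylbenzenesulfonate (both C2 epimers)
Conditions: BnBr (1.05 equiv), K2CO3, acetone, rt
Reagents that add atoms: benzyl bromide, BrCc1ccccc1
Why: Williamson etherification; the phenol is far more acidic than the lactol hydroxyl and is unhindered, so one equivalent of halide should alkylate O7' only.

Step 9
Reactants: 14 4-[(4S)-7-(benzyloxy)-2-hydroxy-5,8-dimethoxychroman-4-yl]-3,5-dimethoxyphenyl 4-methylbenzenesulfonate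
Product: 15 4-[(4S)-7-(benzyloxy)-5,8-dimethoxy-2-oxochroman-4-yl]-3,5-dimethoxyphenyl 4-methylbenzenesulfonate
Conditions: [C5H5NH][CrO3Cl], NaOAc, 4 Å MS, CH2Cl2, rt
Reagents that add atoms: none
Why: Chlorochromate oxidation of a lactol to a lactone through the chromate ester; no free phenol is present in the closed lactol and the buffer protects the diarylmethine, so both anomers converge on one compound.

Step 10
Reactants: 15 4-[(4S)-7-(benzyloxy)-5,8-dimethoxy-2-oxochroman-4-yl]-3,5-dimethoxyphenyl 4-methylbenzenesulfonate
Product: 17 4-[(1R)-1-[4-(benzyloxy)-2-hydroxy-3,6-dimethoxyphenyl]-3-oxo-3-phenylpropyl]-3,5-dimethoxyphenyl 4-methylbenzenesulfonate, via Weinreb amide 16 (not isolated)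
Conditions: MeNH(OMe)·HCl, i-PrMgCl, THF, −20 °C; then PhMgBr, −20 → 0 °C; aq. NH4Cl
Reagents that add atoms: phenylmagnesium bromide, Br[Mg]c1ccccc1
Why: The chloromagnesium amide of N,O-dimethylhydroxylamine opens the activated aryl lactone to the N-methoxy-N-methylamide, and the Grignard reagent then adds once because the five-membered magnesium chelate survives until work-up (Weinreb ketone synthesis); the ketone is reached without an oxidation beside the freed phenol.

Step 11
Reactants: 17 4-[(1R)-1-[4-(benzyloxy)-2-hydroxy-3,6-dimethoxyphenyl]-3-oxo-3-phenylpropyl]-3,5-dimethoxyphenyl 4-methylbenzenesulfonate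
Product: 18 4-[(1R,3R)-1-[4-(benzyloxy)-2-hydroxy-3,6-dimethoxyphenyl]-3-hydroxy-3-phenylpropyl]-3,5-dimethoxyphenyl 4-methylbenzenesulfonate
Conditions: RuCl[(R,R)-TsDPEN](p-cymene) (2 mol%), HCO2H/Et3N (5:2), CH2Cl2, 30 °C
Reagents that add atoms: none
Why: Noyori-type asymmetric transfer hydrogenation of an aryl alkyl ketone; the (R,R) ligand should deliver hydride to give the (R)-carbinol (same sense as for acetophenone), the remote methine having little say, and free phenols are tolerated.

Step 12
Reactants: 18 4-[(1R,3R)-1-[4-(benzyloxy)-2-hydroxy-3,6-dimethoxyphenyl]-3-hydroxy-3-phenylpropyl]-3,5-dimethoxyphenyl 4-methylbenzenesulfonate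
Product: 19 4-[(2S,4S)-7-(benzyloxy)-5,8-dimethoxy-2-phenylchroman-4-yl]-3,5-dimethoxyphenyl 4-methylbenzenesulfonate
Conditions: PPh3, DIAD, THF, 0 °C → rt
Reagents that add atoms: none
Why: Intramolecular Mitsunobu etherification: the phenoxide displaces the oxyphosphonium group in a 6-exo-tet SN2 step with inversion, turning the (R)-carbinol into (2S) and hence the 2,4-trans chroman; an unsubstituted phenyl group gives little tendency to ionise.

Step 13
Reactants: 19 4-[(2S,4S)-7-(benzyloxy)-5,8-dimethoxy-2-phenylchroman-4-yl]-3,5-dimethoxyphenyl 4-methylbenzenesulfonate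
Product: 20 4-[(2S,4S)-7-(benzyloxy)-5,8-dimethoxy-2-phenylchroman-4-yl]-3,5-dimethoxyphenol
Conditions: NaOH, H2O/1,4-dioxane, 80 °C; then aq. HCl to pH 6
Reagents that add atoms: none
Why: Hydroxide attacks sulfur and releases the phenoxide (aryl sulfonate hydrolysis); the substrate holds only ethers at this stage, and the alcohol-free medium prevents formation of an alkylating sulfonate ester.

Step 14
Reactants: 20 4-[(2S,4S)-7-(benzyloxy)-5,8-dimethoxy-2-phenylchroman-4-yl]-3,5-dimethoxyphenol; 21 ethyl (3S)-3-hydroxy-3-phenylpropanoate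
Product: 22 ethyl (3R)-3-{4-[(2S,4S)-7-(benzyloxy)-5,8-dimethoxy-2-phenylchroman-4-yl]-3,5-dimethoxyphenoxy}-3-phenylpropanoate
Conditions: PPh3, DIAD, toluene, 0 °C → rt (slow addition of DIAD)
Reagents that add atoms: none
Why: Intermolecular Mitsunobu etherification with inversion, (S)-alcohol to (R)-aryl ether, which sets C2 of the flavanone; the phenol has two free ortho positions and is the only acidic group present.

Step 15
Reactants: 22 ethyl (3R)-3-{4-[(2S,4S)-7-(benzyloxy)-5,8-dimethoxy-2-phenylchroman-4-yl]-3,5-dimethoxyphenoxy}-3-phenylpropanoate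
Product: 23 (3R)-3-{4-[(2S,4S)-7-(benzyloxy)-5,8-dimethoxy-2-phenylchroman-4-yl]-3,5-dimethoxyphenoxy}-3-phenylpropanoic acid
Conditions: LiOH·H2O, THF/MeOH/H2O, 0 °C → rt; then aq. HCl (pH 3)
Reagents that add atoms: lithium hydroxide, [Li+].[OH-]
Why: Saponification by acyl–oxygen cleavage; low temperature and the mild base should keep E1cB loss of the phenoxide from the β-aryloxy ester in check.

Step 16
Reactants: 23 (3R)-3-{4-[(2S,4S)-7-(benzyloxy)-5,8-dimethoxy-2-phenylchroman-4-yl]-3,5-dimethoxyphenoxy}-3-phenylpropanoic acid
Product: 25 (2R)-6-[(2S,4S)-7-(benzyloxy)-5,8-dimethoxy-2-phenylchroman-4-yl]-5,7-dimethoxy-2-phenylchroman-4-one, via mixed anhydride 24 (not isolated)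
Conditions: (CF3CO)2O, CH2Cl2, 0 °C → rt
Reagents that add atoms: none
Why: Intramolecular Friedel–Crafts acylation through the mixed trifluoroacetic anhydride onto a ring carbon ortho to the ether oxygen and activated by three oxygens; the two ortho carbons are equivalent, so only one constitution can form, and the stereocentres are not involved.

Step 17
Reactants: 25 (2R)-6-[(2S,4S)-7-(benzyloxy)-5,8-dimethoxy-2-phenylchroman-4-yl]-5,7-dimethoxy-2-phenylchroman-4-one
Product: 27 (2R)-5-hydroxy-6-[(2S,4S)-7-hydroxy-5,8-dimethoxy-2-phenylchroman-4-yl]-7-methoxy-2-phenylchroman-4-one, via debenzylated flavanone 26 (not isolated)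
Conditions: BCl3, C6HMe5, CH2Cl2, −78 → −10 °C; MeOH, aq. NaHCO3
Reagents that add atoms: none
Why: Boron trichloride removes the benzyl group at low temperature (the benzyl cation is trapped by pentamethylbenzene) and, on warming, cleaves the one methyl ether that can form a six-membered boron chelate with the C4 carbonyl; the other methoxy groups lack that chelation.

## Compound list

1 | 5-methoxybenzene-1,3-diol | COc1cc(O)cc(O)c1 | starting material
2 | 1-methoxy-3,5-bis(methoxymethoxy)benzene | COCOc1cc(OC)cc(OCOC)c1 | intermediate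
3 | [4-methoxy-2,6-bis(methoxymethoxy)phenyl]lithium | [Li]c1c(OCOC)cc(OC)cc1OCOC | intermediate (not isolated)
4 | dimethyl [4-methoxy-2,6-bis(methoxymethoxy)phenyl]boronate | COB(OC)c1c(OCOC)cc(OC)cc1OCOC | intermediate (not isolated)
5 | 4-methoxy-2,6-bis(methoxymethoxy)phenol | COCOc1cc(OC)cc(OCOC)c1O | intermediate
6 | 2,5-dimethoxy-1,3-bis(methoxymethoxy)benzene | COCOc1cc(OC)cc(OCOC)c1OC | intermediate
7 | 2,5-dimethoxybenzene-1,3-diol | COc1cc(O)c(OC)c(O)c1 | intermediate
8 | 4-hydroxy-2,6-dimethoxybenzaldehyde | COc1cc(O)cc(OC)c1C=O | starting material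
9 | 4-formyl-3,5-dimethoxyphenyl 4-methylbenzenesulfonate | COc1cc(OS(=O)(=O)c2ccc(C)cc2)cc(OC)c1C=O | intermediate
10 | 4-[2-(1,3-dioxolan-2-yl)ethenyl]-3,5-dimethoxyphenyl 4-methylbenzenesulfonate (E/Z mixture) | COc1cc(OS(=O)(=O)c2ccc(C)cc2)cc(OC)c1C=CC1OCCO1 | intermediate (not isolated)
11 | 3,5-dimethoxy-4-[(E)-3-oxoprop-1-enyl]phenyl 4-methylbenzenesulfonate | COc1cc(OS(=O)(=O)c2ccc(C)cc2)cc(OC)c1/C=C/C=O | intermediate
12 | 4-[(1R)-1-(2,4-dihydroxy-3,6-dimethoxyphenyl)-3-oxopropyl]-3,5-dimethoxyphenyl 4-methylbenzenesulfonate | COc1cc(OS(=O)(=O)c2ccc(C)cc2)cc(OC)c1[C@@H](c1c(O)c(OC)c(O)cc1OC)CC=O | intermediate (not isolated)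
13 | 4-[(4S)-2,7-dihydroxy-5,8-dimethoxychroman-4-yl]-3,5-dimethoxyphenyl 4-methylbenzenesulfonate (both C2 epimers) | COc1cc(OS(=O)(=O)c2ccc(C)cc2)cc(OC)c1[C@@H]1CC(O)Oc2c(OC)c(O)cc(OC)c21 | intermediate
14 | 4-[(4S)-7-(benzyloxy)-2-hydroxy-5,8-dimethoxychroman-4-yl]-3,5-dimethoxyphenyl 4-methylbenzenesulfonate (both C2 epimers) | COc1cc(OS(=O)(=O)c2ccc(C)cc2)cc(OC)c1[C@@H]1CC(O)Oc2c(OC)c(OCc3ccccc3)cc(OC)c21 | intermediate
15 | 4-[(4S)-7-(benzyloxy)-5,8-dimethoxy-2-oxochroman-4-yl]-3,5-dimethoxyphenyl 4-methylbenzenesulfonate | COc1cc(OS(=O)(=O)c2ccc(C)cc2)cc(OC)c1[C@@H]1CC(=O)Oc2c(OC)c(OCc3ccccc3)cc(OC)c21 | intermediate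
16 | 4-[(1R)-1-[4-(benzyloxy)-2-hydroxy-3,6-dimethoxyphenyl]-3-[methoxy(methyl)amino]-3-oxopropyl]-3,5-dimethoxyphenyl 4-methylbenzenesulfonate | COc1cc(OS(=O)(=O)c2ccc(C)cc2)cc(OC)c1[C@@H](c1c(O)c(OC)c(OCc2ccccc2)cc1OC)CC(=O)N(C)OC | intermediate (not isolated)
17 | 4-[(1R)-1-[4-(benzyloxy)-2-hydroxy-3,6-dimethoxyphenyl]-3-oxo-3-phenylpropyl]-3,5-dimethoxyphenyl 4-methylbenzenesulfonate | COc1cc(OS(=O)(=O)c2ccc(C)cc2)cc(OC)c1[C@@H](c1c(O)c(OC)c(OCc2ccccc2)cc1OC)CC(=O)c1ccccc1 | intermediate
18 | 4-[(1R,3R)-1-[4-(benzyloxy)-2-hydroxy-3,6-dimethoxyphenyl]-3-hydroxy-3-phenylpropyl]-3,5-dimethoxyphenyl 4-methylbenzenesulfonate | COc1cc(OS(=O)(=O)c2ccc(C)cc2)cc(OC)c1[C@@H](c1c(O)c(OC)c(OCc2ccccc2)cc1OC)C[C@@H](O)c1ccccc1 | intermediate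
19 | 4-[(2S,4S)-7-(benzyloxy)-5,8-dimethoxy-2-phenylchroman-4-yl]-3,5-dimethoxyphenyl 4-methylbenzenesulfonate | COc1cc(OS(=O)(=O)c2ccc(C)cc2)cc(OC)c1[C@@H]1C[C@@H](c2ccccc2)Oc2c(OC)c(OCc3ccccc3)cc(OC)c21 | intermediate
20 | 4-[(2S,4S)-7-(benzyloxy)-5,8-dimethoxy-2-phenylchroman-4-yl]-3,5-dimethoxyphenol | COc1cc(O)cc(OC)c1[C@@H]1C[C@@H](c2ccccc2)Oc2c(OC)c(OCc3ccccc3)cc(OC)c21 | intermediate
21 | ethyl (3S)-3-hydroxy-3-phenylpropanoate | CCOC(=O)C[C@@H](c1ccccc1)O | starting material
22 | ethyl (3R)-3-{4-[(2S,4S)-7-(benzyloxy)-5,8-dimethoxy-2-phenylchroman-4-yl]-3,5-dimethoxyphenoxy}-3-phenylpropanoate | CCOC(=O)C[C@H](c1ccccc1)Oc1cc(OC)c([C@@H]2C[C@@H](c3ccccc3)Oc3c(OC)c(OCc4ccccc4)cc(OC)c32)c(OC)c1 | intermediate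
23 | (3R)-3-{4-[(2S,4S)-7-(benzyloxy)-5,8-dimethoxy-2-phenylchroman-4-yl]-3,5-dimethoxyphenoxy}-3-phenylpropanoic acid | OC(=O)C[C@H](c1ccccc1)Oc1cc(OC)c([C@@H]2C[C@@H](c3ccccc3)Oc3c(OC)c(OCc4ccccc4)cc(OC)c32)c(OC)c1 | intermediate
24 | mixed anhydride of 23 with trifluoroacetic acid | O=C(C[C@H](c1ccccc1)Oc1cc(OC)c([C@@H]2C[C@@H](c3ccccc3)Oc3c(OC)c(OCc4ccccc4)cc(OC)c32)c(OC)c1)OC(=O)C(F)(F)F | intermediate (not isolated)
25 | (2R)-6-[(2S,4S)-7-(benzyloxy)-5,8-dimethoxy-2-phenylchroman-4-yl]-5,7-dimethoxy-2-phenylchroman-4-one | COc1cc2c(c(OC)c1[C@@H]1C[C@@H](c3ccccc3)Oc3c(OC)c(OCc4ccccc4)cc(OC)c31)C(=O)C[C@H](c1ccccc1)O2 | intermediate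
26 | (2R)-6-[(2S,4S)-7-hydroxy-5,8-dimethoxy-2-phenylchroman-4-yl]-5,7-dimethoxy-2-phenylchroman-4-one | COc1cc2c(c(OC)c1[C@@H]1C[C@@H](c3ccccc3)Oc3c(OC)c(O)cc(OC)c31)C(=O)C[C@H](c1ccccc1)O2 | intermediate (not isolated)
27 | (2R)-5-hydroxy-6-[(2S,4S)-7-hydroxy-5,8-dimethoxy-2-phenylchroman-4-yl]-7-methoxy-2-phenylchroman-4-one | COc1cc2c(c(O)c1[C@@H]1C[C@@H](c3ccccc3)Oc3c(OC)c(O)cc(OC)c31)C(=O)C[C@H](c1ccccc1)O2 | target

## Step count and least certain steps

Total: 17 steps. Longest linear sequence: 15 steps (1 to 27 through steps 1–4 and 7–17); the enal branch (8 to 11) adds two steps.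

**Step 7 (key step).** The conjugate addition may be sluggish, because the β-carbon carries a 2,6-dimethoxyaryl group and the nucleophilic carbon is itself flanked by two oxygens. A slow catalysed reaction would let acid-promoted, non-selective addition and a second alkylation at C6' erode enantiomeric purity and yield. The facial sense assumed for the (S)-catalyst would have to be confirmed by correlation; the enantiomeric catalyst is equally available.

Fallback, from 11 and 7, returning at 15: Pinnick oxidation of 11 (NaClO2, NaH2PO4, 2-methylbut-2-ene) should give (2E)-3-{2,6-dimethoxy-4-[(4-methylbenzenesulfonyl)oxy]phenyl}prop-2-enoic acid F1. Trifluoroacetic acid-mediated hydroarylation and lactonisation of F1 with excess 7 should give racemic 4-(7-hydroxy-5,8-dimethoxy-2-oxochroman-4-yl)-3,5-dimethoxyphenyl 4-methylbenzenesulfonate F2. Benzylation as in step 8 should give racemic 4-[7-(benzyloxy)-5,8-dimethoxy-2-oxochroman-4-yl]-3,5-dimethoxyphenyl 4-methylbenzenesulfonate F3. The enantiomers of F3 would be separated by preparative chromatography on a chiral stationary phase to give 15.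

**Step 10.** The Grignard reagents may attack the lactone carbonyl before the amide has formed (over-addition to a tertiary alcohol), or attack the sulfonate sulfur.

Fallback, from 14, returning at 17: ring-opening addition of PhMgBr (excess, THF, 0 °C → rt) to the lactol should give 4-[(1R)-1-[4-(benzyloxy)-2-hydroxy-3,6-dimethoxyphenyl]-3-hydroxy-3-phenylpropyl]-3,5-dimethoxyphenyl 4-methylbenzenesulfonate F4 as both carbinol epimers. Oppenauer oxidation (Al(Ot-Bu)3, acetone, toluene, 80 °C) is a hydride-transfer method that should leave the free electron-rich phenol alone and give 17.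

**Step 14.** The activated β-hydroxy ester may dehydrate to ethyl cinnamate, and partial ionisation at the benzylic carbon would lower the configurational purity of C2.

Fallback, from 20, returning at 25 (it replaces steps 14–16): acetylation ortho to the phenol (Ac2O, BF3·OEt2) should give 1-{3-[(2S,4S)-7-(benzyloxy)-5,8-dimethoxy-2-phenylchroman-4-yl]-6-hydroxy-2,4-dimethoxyphenyl}ethan-1-one F5. Claisen–Schmidt condensation with benzaldehyde (KOH, EtOH) should give (2E)-1-{3-[(2S,4S)-7-(benzyloxy)-5,8-dimethoxy-2-phenylchroman-4-yl]-6-hydroxy-2,4-dimethoxyphenyl}-3-phenylprop-2-en-1-one F6. Oxa-Michael cyclisation (NaOAc, EtOH, reflux) should give 25 together with its C2 epimer (2S)-6-[(2S,4S)-7-(benzyloxy)-5,8-dimethoxy-2-phenylchroman-4-yl]-5,7-dimethoxy-2-phenylchroman-4-one F7. The two are diastereomers, separable by chromatography, and F7 can be re-equilibrated through F6.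

**Step 17.** The Lewis acid may over-react: cleavage of the crowded 8'-methoxy group next to the freed 7'-oxygen, opening of the benzylic C2'–O1' ether, or ring opening of the flavanone to the chalcone with loss of configuration at C2.

Fallback, from 25, returning at 27: chelation-controlled demethylation with MgI2·OEt2 (THF, 50 °C) should touch only the methoxy group peri to the carbonyl and give (2R)-6-[(2S,4S)-7-(benzyloxy)-5,8-dimethoxy-2-phenylchroman-4-yl]-5-hydroxy-7-methoxy-2-phenylchroman-4-one F8. Hydrogenolysis of the benzyl ether (H2, Pd(OH)2/C, EtOAc) should then give 27.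

## Further compounds

F1 | step 7 | (2E)-3-{2,6-dimethoxy-4-[(4-methylbenzenesulfonyl)oxy]phenyl}prop-2-enoic acid | COc1cc(OS(=O)(=O)c2ccc(C)cc2)cc(OC)c1/C=C/C(=O)O
F2 | step 7 | racemic 4-(7-hydroxy-5,8-dimethoxy-2-oxochroman-4-yl)-3,5-dimethoxyphenyl 4-methylbenzenesulfonate | COc1cc(OS(=O)(=O)c2ccc(C)cc2)cc(OC)c1C1CC(=O)Oc2c(OC)c(O)cc(OC)c21
F3 | step 7 | racemic 4-[7-(benzyloxy)-5,8-dimethoxy-2-oxochroman-4-yl]-3,5-dimethoxyphenyl 4-methylbenzenesulfonate | COc1cc(OS(=O)(=O)c2ccc(C)cc2)cc(OC)c1C1CC(=O)Oc2c(OC)c(OCc3ccccc3)cc(OC)c21
F4 | step 10 | 4-[(1R)-1-[4-(benzyloxy)-2-hydroxy-3,6-dimethoxyphenyl]-3-hydroxy-3-phenylpropyl]-3,5-dimethoxyphenyl 4-methylbenzenesulfonate (both C3 epimers) | COc1cc(OS(=O)(=O)c2ccc(C)cc2)cc(OC)c1[C@@H](c1c(O)c(OC)c(OCc2ccccc2)cc1OC)CC(O)c1ccccc1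
F5 | step 14 | 1-{3-[(2S,4S)-7-(benzyloxy)-5,8-dimethoxy-2-phenylchroman-4-yl]-6-hydroxy-2,4-dimethoxyphenyl}ethan-1-one | CC(=O)c1c(O)cc(OC)c([C@@H]2C[C@@H](c3ccccc3)Oc3c(OC)c(OCc4ccccc4)cc(OC)c32)c1OC
F6 | step 14 | (2E)-1-{3-[(2S,4S)-7-(benzyloxy)-5,8-dimethoxy-2-phenylchroman-4-yl]-6-hydroxy-2,4-dimethoxyphenyl}-3-phenylprop-2-en-1-one | O=C(/C=C/c1ccccc1)c1c(O)cc(OC)c([C@@H]2C[C@@H](c3ccccc3)Oc3c(OC)c(OCc4ccccc4)cc(OC)c32)c1OC
F7 | step 14 | (2S)-6-[(2S,4S)-7-(benzyloxy)-5,8-dimethoxy-2-phenylchroman-4-yl]-5,7-dimethoxy-2-phenylchroman-4-one | COc1cc2c(c(OC)c1[C@@H]1C[C@@H](c3ccccc3)Oc3c(OC)c(OCc4ccccc4)cc(OC)c31)C(=O)C[C@@H](c1ccccc1)O2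
F8 | step 17 | (2R)-6-[(2S,4S)-7-(benzyloxy)-5,8-dimethoxy-2-phenylchroman-4-yl]-5-hydroxy-7-methoxy-2-phenylchroman-4-one | COc1cc2c(c(O)c1[C@@H]1C[C@@H](c3ccccc3)Oc3c(OC)c(OCc4ccccc4)cc(OC)c31)C(=O)C[C@H](c1ccccc1)O2
A1 | alternative 1 | 6-[(2S,4-trans)-7-(benzyloxy)-5,8-dimethoxy-2-phenylchroman-4-yl]-5,7-dimethoxy-2-phenyl-4H-chromen-4-one | COc1cc2OC(c3ccccc3)=CC(=O)c2c(OC)c1[C@@H]1C[C@@H](c2ccccc2)Oc2c(OC)c(OCc3ccccc3)cc(OC)c21
A2 | alternative 1 | 4-[(2S,4-trans)-7-(benzyloxy)-5,8-dimethoxy-2-phenylchroman-4-yl]-2-iodo-3,5-dimethoxyphenol | COc1cc(O)c(I)c(OC)c1[C@@H]1C[C@@H](c2ccccc2)Oc2c(OC)c(OCc3ccccc3)cc(OC)c21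
A3 | alternative 1 | ethynylbenzene | C#Cc1ccccc1
A4 | alternative 1 | 1-{3-[(2S,4-trans)-7-(benzyloxy)-5,8-dimethoxy-2-phenylchroman-4-yl]-6-hydroxy-2,4-dimethoxyphenyl}-3-phenylprop-2-yn-1-one | COc1cc(O)c(C(=O)C#Cc2ccccc2)c(OC)c1[C@@H]1C[C@@H](c2ccccc2)Oc2c(OC)c(OCc3ccccc3)cc(OC)c21
A5 | alternative 2 | (2S,4-trans)-7-(benzyloxy)-4-[2,6-dimethoxy-4-(pivaloyloxy)phenyl]-2-phenylchroman-5,8-diol | COc1cc(OC(=O)C(C)(C)C)cc(OC)c1[C@@H]1C[C@@H](c2ccccc2)Oc2c(O)c(OCc3ccccc3)cc(O)c21
A6 | alternative 2 | 4-{(3S)-1-[4-(benzyloxy)-3,6-dioxocyclohexa-1,4-dien-1-yl]-3-hydroxy-3-phenylpropyl}-3,5-dimethoxyphenyl pivalate (C1 of the chain configured as C4' of the target) | COc1cc(OC(=O)C(C)(C)C)cc(OC)c1[C@@H](C1=CC(=O)C(OCc2ccccc2)=CC1=O)C[C@H](O)c1ccccc1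
A7 | alternative 3 | 7-(benzyloxy)-4-[2,6-dimethoxy-4-(triisopropylsilyloxy)phenyl]-5,8-dimethoxychroman-2-one (C4 as in the target) | COc1cc(O[Si](C(C)C)(C(C)C)C(C)C)cc(OC)c1[C@@H]1CC(=O)Oc2c(OC)c(OCc3ccccc3)cc(OC)c21
A8 | alternative 3 | 6-(benzyloxy)-3-[2,6-dimethoxy-4-(triisopropylsilyloxy)phenyl]-4,7-dimethoxyindan-1-one (C3 configured as C4' of the target) | COc1cc(O[Si](C(C)C)(C(C)C)C(C)C)cc(OC)c1[C@@H]1CC(=O)c2c(OC)c(OCc3ccccc3)cc(OC)c21
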